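The 1,2-dioxane (O1–O2–C3–C4–C5–C6) is closed last, at its quaternary carbon. C6 holds O1, a methyl group, ring carbon C5 and the C7 methylene, the same array as the fully substituted carbon of a 2-alkyl-2-methyloxirane whose CH2 is C7. A (3S)-hydroperoxide therefore opens an (S)-epoxide at that carbon under mild acid: one operation forms C6–O1 with inversion, closes the six-membered peroxide, fixes the quaternary stereocentre and releases C7 as CH2OH for the side chain. The precursor is an acyclic epoxy hydroperoxide carrying an α-methylene ester, which is reduced afterwards to the C2 methyl centre.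

Key step: step 9

Numbering used throughout: C1 is the ester carbon, C2 the CH(CH3) carbon, C3–C6 the ring carbons (O2 on C3, O1 on C6), C7–C14 the side chain, with the methylidene on C10. The target is (2S,3S,6R), with the C3 arm and the C7 arm cis on the ring.

Remark on the epoxide: inversion at C6 requires the (2S)-oxirane. Epoxide hydrolases characteristically consume that enantiomer of 2-alkyl-2-methyloxiranes, so the centre is taken instead from (R)-2-methylglycidol, which is opened to the S diol and re-closed with retention.

Assumption: (DHQD)2PHAL is taken to give 3S in step 7; the pseudoenantiomeric (DHQ)2PHAL gives the other C3 configuration and would replace it if the first run showed the opposite sense.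

Assumption: (R)-2-methylglycidol and the symmetric β-keto bis-phosphonate used in step 14 are treated as catalogue compounds.

Step 1
Reactants: 1 (R)-2-methylglycidol, [(2R)-2-methyloxiran-2-yl]methanol; 2 allylmagnesium chloride
Product: 3 (2S)-2-methylhex-5-ene-1,2-diol
Conditions: allylMgCl (2.5 equiv), CuI (10 mol %), THF, −30 → 0 °C; aq. NH4Cl
Reagents that add atoms: none
Why: Copper-catalysed Grignard opening of an epoxide: after the first equivalent has deprotonated the hydroxyl, allyl attacks the unsubstituted ring CH2 (Payne migration of this alkoxide is degenerate and leads to the same diol), so the quaternary centre of 1 passes unchanged into the tertiary carbinol and is called S only because the CIP ranks of the two CH2 arms swap.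

Step 2
Reactants: 3 (2S)-2-methylhex-5-ene-1,2-diol
Product: 5 (2S)-2-(but-3-en-1-yl)-2-methyloxirane, via primary tosylate 4 (not isolated)
Conditions: TsCl, Et3N, Bu2SnO (2 mol %), CH2Cl2, 0 °C; then 50% aq. NaOH, Bu4NHSO4 (cat.), rt
Reagents that add atoms: none
Why: Tin-catalysed selective sulfonylation of the primary hydroxyl followed by intramolecular Williamson etherification (3-exo-tet displacement by the tertiary alkoxide) closes the oxirane on C7 without breaking a bond to the quaternary carbon, so its configuration is retained; the volatile product is carried on as a dried CH2Cl2 solution.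

Step 3
Reactants: 5 (2S)-2-(but-3-en-1-yl)-2-methyloxirane
Product: 7 3-[(2S)-2-methyloxiran-2-yl]propanal, via secondary ozonide 6 (not isolated)
Conditions: O3, CH2Cl2, −78 °C; then Me2S, −78 °C → rt
Reagents that add atoms: ozone, O=[O+][O-]
Why: Criegee ozonolysis with reductive work-up cleaves the only C=C bond to the aldehyde, the oxirane being inert to ozone and to dimethyl sulfide at low temperature.

Step 4
Reactants: 7 3-[(2S)-2-methyloxiran-2-yl]propanal; 8 methyl acrylate
Product: 9 methyl 2-{(1RS)-1-hydroxy-3-[(2S)-2-methyloxiran-2-yl]propyl}prop-2-enoate (both C3 epimers)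
Conditions: DABCO (0.5 equiv), methyl acrylate (3 equiv), MeOH (cat.), rt, several days
Reagents that add atoms: none
Why: Morita–Baylis–Hillman reaction, in which the DABCO-derived ammonium enolate of 8 adds to the unhindered aliphatic aldehyde; the carbinol centre forms without control, which does not matter because step 7 erases and resets it.

Step 5
Reactants: 9 methyl 2-{(1RS)-1-hydroxy-3-[(2S)-2-methyloxiran-2-yl]propyl}prop-2-enoate
Product: 10 methyl 2-{(1RS)-1-[(tert-butoxycarbonyl)oxy]-3-[(2S)-2-methyloxiran-2-yl]propyl}prop-2-enoate
Conditions: Boc2O, DMAP (10 mol %), CH2Cl2, 0 °C → rt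
Reagents that add atoms: di-tert-butyl dicarbonate, CC(C)(C)OC(=O)OC(=O)OC(C)(C)C
Why: DMAP-catalysed acylation of the secondary allylic alcohol installs the tert-butyl carbonate that later serves both as leaving group and as source of the tert-butoxide base.

Step 6
Reactants: 11 2,3-dimethylbut-2-ene
Product: 13 2-methoxypropan-2-yl hydroperoxide, via acetone carbonyl oxide 12 (not isolated)
Conditions: O3, CH2Cl2/MeOH (4:1), −78 °C
Reagents that add atoms: ozone, O=[O+][O-]; methanol, CO
Why: Ozonolysis in a participating solvent: the Criegee carbonyl oxide released from the tetrasubstituted alkene is intercepted by methanol to give an α-methoxy hydroperoxide, that is, a hydroperoxide whose second oxygen is masked as an acid-labile ketal.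

Step 7
Reactants: 10 methyl 2-{(1RS)-1-[(tert-butoxycarbonyl)oxy]-3-[(2S)-2-methyloxiran-2-yl]propyl}prop-2-enoate; 13 2-methoxypropan-2-yl hydroperoxide
Product: 14 methyl 2-{(1S)-1-[(2-methoxypropan-2-yl)peroxy]-3-[(2S)-2-methyloxiran-2-yl]propyl}prop-2-enoate
Conditions: (DHQD)2PHAL (10 mol %), 13 (2 equiv), PhCF3, 25–35 °C
Reagents that add atoms: none
Why: Lewis-base-catalysed asymmetric allylic substitution of a Morita–Baylis–Hillman carbonate (SN2′–SN2′): the quinuclidine nitrogen adds to the acrylate terminus and expels tert-butyl carbonate, whose tert-butoxide deprotonates 13, and the peroxide anion then attacks the planar allylammonium at C3 inside the chiral pocket, so both epimers of 10 converge and the catalyst alone sets 3S.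

Step 8
Reactants: 14 methyl 2-{(1S)-1-[(2-methoxypropan-2-yl)peroxy]-3-[(2S)-2-methyloxiran-2-yl]propyl}prop-2-enoate
Product: 15 methyl 2-{(1S)-1-hydroperoxy-3-[(2S)-2-methyloxiran-2-yl]propyl}prop-2-enoate
Conditions: AcOH/THF/H2O (4:2:1), 0 °C → rt, short contact; cold aq. NaHCO3 work-up; used at once
Reagents that add atoms: none
Why: Acid-catalysed hydrolysis of the monoperoxyketal cleaves its ketal C–O bond much faster than aqueous acetic acid opens a dialkyl oxirane, releasing the free secondary hydroperoxide with C3 and the O–O bond untouched; 15 is not stored (allylic hydroperoxides can transpose by the radical Schenck rearrangement), and any portion that has already cyclised is simply 16.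

Step 9
Reactants: 15 methyl 2-{(1S)-1-hydroperoxy-3-[(2S)-2-methyloxiran-2-yl]propyl}prop-2-enoate
Product: 16 methyl 2-[(3S,6R)-6-(hydroxymethyl)-6-methyl-1,2-dioxan-3-yl]prop-2-enoate
Conditions: CSA (10 mol %), CH2Cl2, 0 °C; Et3N quench
Reagents that add atoms: none
Why: Protonation of the oxirane oxygen lengthens the C6–O bond and the terminal oxygen of the C3 hydroperoxide attacks C6 from the side opposite the departing oxygen, giving the dioxane after proton loss; this is the acid-catalysed cyclisation of epoxy hydroperoxides to cyclic peroxides, the peroxide counterpart of exo-selective epoxy-alcohol cyclisations. The 1,2-dioxane closes in a 6-exo-tet mode, with C6 attacked and the breaking C6–O bond outside the new ring. The new quaternary stereocentre C6 is controlled by the epoxide configuration through inversion (2S-oxirane to 6R), while C3 from step 7 is not touched, so the cis relation of the acrylate arm and the hydroxymethyl arm follows from two independent reagent-controlled centres. The step needs attack at the substituted carbon instead of 7-endo attack at C7, and an SN2-like instead of a carbocationic opening: the methyl and alkyl groups polarise the C6–O bond toward C6, the six-membered transition state beats the seven-membered one, and a catalytic sulfonic acid in cold CH2Cl2 without external nucleophile keeps the opening concerted and excludes solvolysis. The electron-poor acrylate disfavours the vinyl migration that Hock cleavage of the allylic hydroperoxide would need. Because C3 and C6 are set independently, their minor stereochemical impurities should end up mainly in the trans-dioxane, which chromatography removes here.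

Step 10
Reactants: 16 methyl 2-[(3S,6R)-6-(hydroxymethyl)-6-methyl-1,2-dioxan-3-yl]prop-2-enoate
Product: 17 methyl (2S)-2-[(3S,6R)-6-(hydroxymethyl)-6-methyl-1,2-dioxan-3-yl]propanoate
Conditions: ene-reductase (Old Yellow Enzyme family, chosen from a panel for 2S), NADP+ (cat.), D-glucose, glucose dehydrogenase, phosphate buffer pH 7, 5% DMSO, 30 °C
Reagents that add atoms: none
Why: Flavin-dependent ene-reductase reduction of an α-methylene ester: hydride passes from FMNH2 to the terminal CH2 and an active-site tyrosine protonates C2 on the opposite face, so the C2 configuration is imposed by the binding mode of the enzyme and the panel member (wild type or a pocket variant with reversed binding) that gives 2S is used, while the neutral metal-free medium should leave the O–O bond intact.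

Step 11
Reactants: 17 methyl (2S)-2-[(3S,6R)-6-(hydroxymethyl)-6-methyl-1,2-dioxan-3-yl]propanoate
Product: 18 methyl (2S)-2-[(3S,6R)-6-formyl-6-methyl-1,2-dioxan-3-yl]propanoate
Conditions: Dess–Martin periodinane, CH2Cl2, 0 °C → rt
Reagents that add atoms: none
Why: Dess–Martin oxidation converts the neopentyl-type primary alcohol into the aldehyde under non-basic, metal-free conditions that dialkyl peroxides tolerate, and the α-carbon C6 is quaternary and cannot epimerise.

Step 12
Reactants: 19 ethyl 4-bromobutanoate
Product: 20 5-bromo-2-methylpentan-2-ol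
Conditions: MeMgBr (2.2 equiv), Et2O, −20 → 0 °C; aq. NH4Cl
Reagents that add atoms: methylmagnesium bromide, C[Mg]Br
Why: Double Grignard addition to the ester gives the tertiary alcohol, and keeping the mixture at or below 0 °C until the quench prevents the magnesium alkoxide from displacing the remote primary bromide.

Step 13
Reactants: 20 5-bromo-2-methylpentan-2-ol
Product: 21 [(5-bromo-2-methylpentan-2-yl)oxy]triethylsilane
Conditions: TESCl, imidazole, DMAP (cat.), DMF, rt
Reagents that add atoms: chlorotriethylsilane, CC[Si](Cl)(CC)CC
Why: Silylation of the tertiary alcohol blocks alkoxide formation and 5-exo cyclisation to a tetrahydrofuran during the base-mediated alkylation that follows.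

Step 14
Reactants: 21 [(5-bromo-2-methylpentan-2-yl)oxy]triethylsilane; 22 tetraethyl (2-oxopropane-1,3-diyl)bis(phosphonate)
Product: 24 tetraethyl (7-hydroxy-7-methyl-2-oxooctane-1,3-diyl)bis(phosphonate), via silyl ether 23 (not isolated)
Conditions: NaH (1.0 equiv), 22 (1.5 equiv), NaI (cat.), DMF, 60 °C; then 1 M HCl, THF, rt
Reagents that add atoms: none
Why: C-Alkylation of the sodium enolate of the symmetric β-keto bis-phosphonate (Finkelstein-assisted SN2; the two CH2 groups are equivalent, so only one monoalkylation product exists and excess 22 suppresses dialkylation), after which dilute acid removes the silyl ether to give the hydroxy linchpin as a racemate whose stereocentre is destroyed in step 17.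

Step 15
Reactants: 18 methyl (2S)-2-[(3S,6R)-6-formyl-6-methyl-1,2-dioxan-3-yl]propanoate; 24 tetraethyl (7-hydroxy-7-methyl-2-oxooctane-1,3-diyl)bis(phosphonate)
Product: 25 methyl (2S)-2-{(3S,6R)-6-[(1E)-4-(diethoxyphosphoryl)-8-hydroxy-8-methyl-3-oxonon-1-en-1-yl]-6-methyl-1,2-dioxan-3-yl}propanoate (both C10 epimers)
Conditions: Ba(OH)2·8H2O (activated), THF/H2O (40:1), 0 °C → rt
Reagents that add atoms: none
Why: Horner–Wadsworth–Emmons olefination under mild barium hydroxide conditions: the unsubstituted, more acidic and less hindered P–CH2–C=O terminus of 24 reacts with the hindered aldehyde to give the (E)-enone, while the alkyl-substituted phosphonate carbon is too encumbered to compete and is kept for step 17.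

Step 16
Reactants: 25 methyl (2S)-2-{(3S,6R)-6-[(1E)-4-(diethoxyphosphoryl)-8-hydroxy-8-methyl-3-oxonon-1-en-1-yl]-6-methyl-1,2-dioxan-3-yl}propanoate
Product: 26 methyl (2S)-2-{(3S,6R)-6-[4-(diethoxyphosphoryl)-8-hydroxy-8-methyl-3-oxononyl]-6-methyl-1,2-dioxan-3-yl}propanoate (both C10 epimers)
Conditions: dipotassium azodicarboxylate, AcOH, MeOH/CH2Cl2, 0 °C → rt, repeated charges
Reagents that add atoms: none
Why: Diimide reduction (concerted syn transfer of H2 from HN=NH generated in situ) saturates the C7=C8 bond and is the standard way to hydrogenate an alkene beside an O–O bond, which it does not reduce.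

Step 17
Reactants: 26 methyl (2S)-2-{(3S,6R)-6-[4-(diethoxyphosphoryl)-8-hydroxy-8-methyl-3-oxononyl]-6-methyl-1,2-dioxan-3-yl}propanoate
Product: 27 aikupikoxide D, methyl (2S)-2-[(3S,6R)-6-(8-hydroxy-8-methyl-4-methylidene-3-oxononyl)-6-methyl-1,2-dioxan-3-yl]propanoate
Conditions: 37% aq. CH2O, K2CO3, THF, rt
Reagents that add atoms: formaldehyde, C=O
Why: Horner–Wadsworth–Emmons methylenation of the α-substituted β-ketophosphonate with aqueous formaldehyde and carbonate builds the C10 methylidene exactly at the phosphonate-bearing carbon, so the regiochemistry of the enone is dictated by the linchpin and the free tertiary alcohol needs no protection.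

Compound list

1 | (R)-2-methylglycidol, [(2R)-2-methyloxiran-2-yl]methanol | OC[C@]1(C)CO1 | starting material
2 | allylmagnesium chloride | C=CC[Mg]Cl | starting material
3 | (2S)-2-methylhex-5-ene-1,2-diol | C=CCC[C@](C)(O)CO | intermediate
4 | (2S)-2-hydroxy-2-methylhex-5-en-1-yl 4-methylbenzenesulfonate (primary tosylate, formed in the flask) | C=CCC[C@](C)(O)COS(=O)(=O)c1ccc(C)cc1 | intermediate
5 | (2S)-2-(but-3-en-1-yl)-2-methyloxirane | C=CCC[C@@]1(C)CO1 | intermediate
6 | 3-{2-[(2S)-2-methyloxiran-2-yl]ethyl}-1,2,4-trioxolane (secondary ozonide, formed in the flask, both epimers at the ozonide carbon) | C1OC(CC[C@@]2(C)CO2)OO1 | intermediate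
7 | 3-[(2S)-2-methyloxiran-2-yl]propanal | O=CCC[C@@]1(C)CO1 | intermediate
8 | methyl acrylate | C=CC(=O)OC | starting material
9 | methyl 2-{(1RS)-1-hydroxy-3-[(2S)-2-methyloxiran-2-yl]propyl}prop-2-enoate | C=C(C(=O)OC)C(O)CC[C@@]1(C)CO1 | intermediate
10 | methyl 2-{(1RS)-1-[(tert-butoxycarbonyl)oxy]-3-[(2S)-2-methyloxiran-2-yl]propyl}prop-2-enoate | C=C(C(=O)OC)C(OC(=O)OC(C)(C)C)CC[C@@]1(C)CO1 | intermediate
11 | 2,3-dimethylbut-2-ene | CC(C)=C(C)C | starting material
12 | acetone carbonyl oxide, propan-2-one O-oxide (formed in the flask) | CC(C)=[O+][O-] | intermediate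
13 | 2-methoxypropan-2-yl hydroperoxide | COC(C)(C)OO | intermediate
14 | methyl 2-{(1S)-1-[(2-methoxypropan-2-yl)peroxy]-3-[(2S)-2-methyloxiran-2-yl]propyl}prop-2-enoate | C=C(C(=O)OC)[C@@H](OOC(C)(C)OC)CC[C@@]1(C)CO1 | intermediate
15 | methyl 2-{(1S)-1-hydroperoxy-3-[(2S)-2-methyloxiran-2-yl]propyl}prop-2-enoate | C=C(C(=O)OC)[C@@H](OO)CC[C@@]1(C)CO1 | intermediate
16 | methyl 2-[(3S,6R)-6-(hydroxymethyl)-6-methyl-1,2-dioxan-3-yl]prop-2-enoate | OC[C@@]1(C)CC[C@@H](C(=C)C(=O)OC)OO1 | intermediate
17 | methyl (2S)-2-[(3S,6R)-6-(hydroxymethyl)-6-methyl-1,2-dioxan-3-yl]propanoate | OC[C@@]1(C)CC[C@@H]([C@H](C)C(=O)OC)OO1 | intermediate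
18 | methyl (2S)-2-[(3S,6R)-6-formyl-6-methyl-1,2-dioxan-3-yl]propanoate | O=C[C@@]1(C)CC[C@@H]([C@H](C)C(=O)OC)OO1 | intermediate
19 | ethyl 4-bromobutanoate | CCOC(=O)CCCBr | starting material
20 | 5-bromo-2-methylpentan-2-ol | CC(C)(O)CCCBr | intermediate
21 | [(5-bromo-2-methylpentan-2-yl)oxy]triethylsilane | CC[Si](CC)(CC)OC(C)(C)CCCBr | intermediate
22 | tetraethyl (2-oxopropane-1,3-diyl)bis(phosphonate) | CCOP(=O)(OCC)CC(=O)CP(=O)(OCC)OCC | starting material
23 | tetraethyl {7-methyl-2-oxo-7-[(triethylsilyl)oxy]octane-1,3-diyl}bis(phosphonate) (silyl ether, formed in the flask, racemic) | CCOP(=O)(OCC)CC(=O)C(CCCC(C)(C)O[Si](CC)(CC)CC)P(=O)(OCC)OCC | intermediate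
24 | tetraethyl (7-hydroxy-7-methyl-2-oxooctane-1,3-diyl)bis(phosphonate) (racemic) | CCOP(=O)(OCC)CC(=O)C(CCCC(C)(C)O)P(=O)(OCC)OCC | intermediate
25 | methyl (2S)-2-{(3S,6R)-6-[(1E)-4-(diethoxyphosphoryl)-8-hydroxy-8-methyl-3-oxonon-1-en-1-yl]-6-methyl-1,2-dioxan-3-yl}propanoate | CCOP(=O)(OCC)C(CCCC(C)(C)O)C(=O)/C=C/[C@@]1(C)CC[C@@H]([C@H](C)C(=O)OC)OO1 | intermediate
26 | methyl (2S)-2-{(3S,6R)-6-[4-(diethoxyphosphoryl)-8-hydroxy-8-methyl-3-oxononyl]-6-methyl-1,2-dioxan-3-yl}propanoate | CCOP(=O)(OCC)C(CCCC(C)(C)O)C(=O)CC[C@@]1(C)CC[C@@H]([C@H](C)C(=O)OC)OO1 | intermediate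
27 | aikupikoxide D, methyl (2S)-2-[(3S,6R)-6-(8-hydroxy-8-methyl-4-methylidene-3-oxononyl)-6-methyl-1,2-dioxan-3-yl]propanoate | C=C(CCCC(C)(C)O)C(=O)CC[C@@]1(C)CC[C@@H]([C@H](C)C(=O)OC)OO1 | target

Total step count: 17 (13 in the main line, 1 for the peroxide reagent, 3 for the phosphonate linchpin).
Longest linear sequence: 13 steps (steps 1–5, 7–11 and 15–17).

Steps most likely to fail

Step 10, the ene-reductase reduction. The enzyme may not accept an acrylate with so large an α-substituent, hydride and proton may be delivered with the wrong facial sense, or the reduced flavin may reduce the O–O bond. The fallback gives up catalyst control and relies on separation. It sets out from 16: diimide (dipotassium azodicarboxylate, AcOH, MeOH/CH2Cl2) should reduce the acrylate without touching the peroxide, giving 17 together with its C2 epimer, methyl (2R)-2-[(3S,6R)-6-(hydroxymethyl)-6-methyl-1,2-dioxan-3-yl]propanoate F1. Preparative chromatography of the two alcohols should remove F1, and the route is rejoined at 17.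

Step 7, the asymmetric allylic peroxidation. An aliphatic Morita–Baylis–Hillman carbonate may turn over slowly, facial discrimination at C3 may be poor, and some linear SN2′ product may form. The fallback makes the hydroperoxide by a singlet-oxygen ene reaction and accepts a mixture at C3. It sets out from 7: Wittig olefination with methyl 2-(triphenylphosphoranylidene)propanoate in CH2Cl2 should give methyl (2E)-2-methyl-5-[(2S)-2-methyloxiran-2-yl]pent-2-enoate F2. Schenck ene reaction of F2 (O2, visible light, tetraphenylporphyrin, CH2Cl2, 0 °C) abstracts hydrogen from the methyl group geminal to the ester and should give 15 directly, mixed with its C3 epimer, methyl 2-{(1R)-1-hydroperoxy-3-[(2S)-2-methyloxiran-2-yl]propyl}prop-2-enoate F3. The route is rejoined at 15; step 9 is run on the mixture, and the trans-dioxane from F3, methyl 2-[(3R,6R)-6-(hydroxymethyl)-6-methyl-1,2-dioxan-3-yl]prop-2-enoate F4, is separated from 16 by chromatography.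

Step 9, the key cyclisation. The opening may become carbocation-like and lose stereospecificity at C6, the hydroperoxide may attack C7 in the 7-endo sense, or the epoxide may rearrange to an aldehyde before it is trapped. The fallback forms the same two C–O bonds in the reverse order and closes the ring at C3. It sets out from 10: perhydrolysis of the epoxide with ethereal H2O2 and catalytic phosphomolybdic acid should open it at the tertiary carbon with inversion and give methyl 2-[(1RS,4R)-1-[(tert-butoxycarbonyl)oxy]-4-hydroperoxy-5-hydroxy-4-methylpentyl]prop-2-enoate F5. Treatment of F5 with (DHQD)2PHAL (or DABCO) in toluene should then close the dioxane by intramolecular SN2′–SN2′ substitution of the carbonate by the more acidic hydroperoxide. The route is rejoined at 16, after chromatographic removal of any F4.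

Further compounds
F1 | step 10 | methyl (2R)-2-[(3S,6R)-6-(hydroxymethyl)-6-methyl-1,2-dioxan-3-yl]propanoate | OC[C@@]1(C)CC[C@@H]([C@@H](C)C(=O)OC)OO1
F2 | step 7 | methyl (2E)-2-methyl-5-[(2S)-2-methyloxiran-2-yl]pent-2-enoate | COC(=O)/C(C)=C/CC[C@@]1(C)CO1
F3 | step 7 | methyl 2-{(1R)-1-hydroperoxy-3-[(2S)-2-methyloxiran-2-yl]propyl}prop-2-enoate | C=C(C(=O)OC)[C@H](OO)CC[C@@]1(C)CO1
F4 | step 7 | methyl 2-[(3R,6R)-6-(hydroxymethyl)-6-methyl-1,2-dioxan-3-yl]prop-2-enoate | OC[C@@]1(C)CC[C@H](C(=C)C(=O)OC)OO1
F5 | step 9 | methyl 2-[(1RS,4R)-1-[(tert-butoxycarbonyl)oxy]-4-hydroperoxy-5-hydroxy-4-methylpentyl]prop-2-enoate | C=C(C(=O)OC)C(OC(=O)OC(C)(C)C)CC[C@@](C)(OO)CO
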